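**Assumptions**
- Agrimol F as drawn has no stereocentres and no stereogenic axis. It is achiral, so the "single enantiomer" requirement is trivially met and nothing needs to be set or protected from scrambling.
- 2-Methylphloroglucinol (2,4,6-trihydroxytoluene) is taken to be commercially available. The butyryl and acetyl groups are introduced by acylation.
- In 3-methyl-2,4,6-trihydroxyacylphenones, the 2-OH (flanked by the C-methyl and the acyl group, and chelated to the C=O) is the last to be alkylated. I rely on this for the 4,6-di-O-benzylation in Steps 3 and 9.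

**Retrosynthetic overview**
1. Disconnect the two Ar–CH2–Ar bonds (o-quinone-methide-type diarylmethane disconnections). This gives a central 2,4,6-trihydroxybutyrophenone nucleophile and two different fully substituted terminal units (acetyl and butyryl) used as masked o-QMs (benzodioxaborins).
2. Each terminal unit comes from 2-methylphloroglucinol by acylation, 4,6-di-O-benzylation (the hindered 2-OH stays free), 2-O-methylation, debenzylation, then boronate-assisted ortho-hydroxymethylation.
3. All three arenes are preformed, so no ring is built. The arenes are joined in sequence: acetyl unit to central ring first, then butyryl unit. No protecting groups remain at the end.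

**Route**

Step 1
Reactants: 1 phloroglucinol; 2 butyric acid
Product: 3 2',4',6'-trihydroxybutyrophenone
Conditions: BF3·OEt2 (neat, excess), 90 °C, 2 h; aq. NaOAc work-up
Reagents that add atoms: butyric acid, CCCC(=O)O
Why: BF3-mediated Friedel–Crafts (Nencki-type) C-acylation of the highly nucleophilic phloroglucinol; the product is deactivated toward a second acylation.

Step 2
Reactants: 4 2-methylphloroglucinol (2-methylbenzene-1,3,5-triol); 5 acetic acid
Product: 6 1-(2,4,6-trihydroxy-3-methylphenyl)ethan-1-one
Conditions: BF3·OEt2, 80 °C, 3 h
Reagents that add atoms: acetic acid, CC(=O)O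
Why: Friedel–Crafts acylation; the two free ring positions of 4 are equivalent by symmetry, so there is no regiochemical issue.

Step 3
Reactants: 6; 7 benzyl bromide
Product: 8 1-(4,6-bis(benzyloxy)-2-hydroxy-3-methylphenyl)ethan-1-one
Conditions: BnBr (2.2 equiv), K2CO3 (2.5 equiv), acetone, reflux, 12 h
Reagents that add atoms: benzyl bromide, BrCc1ccccc1
Why: Williamson O-alkylation. The 4-OH is the most acidic and the 6-OH is unhindered; the 2-OH is shielded by the flanking methyl and the C=O chelate, so it stays free.

Step 4
Reactants: 8; 9 iodomethane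
Product: 10 1-(4,6-bis(benzyloxy)-2-methoxy-3-methylphenyl)ethan-1-one
Conditions: MeI (5 equiv), K2CO3 (4 equiv), DMF, 60 °C, 8 h
Reagents that add atoms: iodomethane, CI
Why: Williamson methylation of the remaining chelated phenol. The small electrophile and polar aprotic solvent overcome the hindrance and give the OMe flanked by the acyl group and the methyl.

Step 5
Reactants: 10
Product: 11 1-(4,6-dihydroxy-2-methoxy-3-methylphenyl)ethan-1-one
Conditions: H2 (1 atm), 10% Pd/C, EtOAc/EtOH 1:1, rt, 3 h
Reagents that add atoms: none
Why: Catalytic hydrogenolysis removes both benzyl ethers. The twisted, hindered aryl ketone and the aryl methyl ether are untouched.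

Step 6
Reactants: 11; 12 paraformaldehyde; 13 phenylboronic acid
Product: 14 2-phenyl-4H-1,3,2-benzodioxaborin of 1-(4,6-dihydroxy-5-(hydroxymethyl)-2-methoxy-3-methylphenyl)ethanone (masked o-QM, acetyl series)
Conditions: (CH2O)n (4 equiv), PhB(OH)2 (1.5 equiv), EtCO2H (10 mol%), toluene, reflux, Dean–Stark, 6 h; filter and concentrate
Reagents that add atoms: paraformaldehyde, C=O; phenylboronic acid, OB(O)c1ccccc1
Why: Casiraghi-type boronate-directed ortho-hydroxymethylation at the only free ring carbon, C5, which sits between two OH groups. The boronate traps the benzylic alcohol and prevents the usual dimerisation of hydroxymethyl-phloroglucinols.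

Step 7 (key step)
Reactants: 14; 3 (3.0 equiv)
Product: 15 1-(2,4,6-trihydroxy-3-[5-acetyl-2,4-dihydroxy-... i.e. (3-acetyl-2,6-dihydroxy-4-methoxy-5-methylbenzyl)]phenyl)butan-1-one, i.e. mono-benzylated central ring
Conditions: 3 (3.0 equiv), 2,6-lutidine (20 mol%), MeCN/H2O 20:1, 80 °C, 16 h; silica chromatography (excess 3 recovered)
Reagents that add atoms: none
Why: Proposed new method: 14 is an isolable boron-masked o-QM of a fully oxygenated acylphenol. On heating with wet MeCN and mild base, benzylic C–O–B ionisation, pushed by the adjacent phenol oxygens, gives a boron-bound o-quinone methide. C3 of the acylphloroglucinol 3, flanked by two oxygen groups, adds to it in a 1,4-Friedel–Crafts-type conjugate addition, and rearomatisation releases PhB(OH)2. The closest known reactions are boronic-acid-mediated o-QM generation and conjugate addition, plus Casiraghi hydroxymethylation. Here a stable benzodioxaborin of a tetra-oxygenated acylphenol is used as a traceless o-QM surrogate for C–H benzylation of an acylphloroglucinol, which I am not aware of. Unit 14 has no free ring C–H, so it cannot self-condense; O-benzylation is reversible. The excess of 3 suppresses double benzylation. No stereocentre is formed.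

Step 8
Reactants: 4; 2 butyric acid
Product: 16 1-(2,4,6-trihydroxy-3-methylphenyl)butan-1-one
Conditions: BF3·OEt2, 90 °C, 3 h
Reagents that add atoms: butyric acid, CCCC(=O)O
Why: Friedel–Crafts acylation, as in Step 2.

Step 9
Reactants: 16; 7 benzyl bromide
Product: 17 1-(4,6-bis(benzyloxy)-2-hydroxy-3-methylphenyl)butan-1-one
Conditions: BnBr (2.2 equiv), K2CO3 (2.5 equiv), acetone, reflux, 12 h
Reagents that add atoms: benzyl bromide, BrCc1ccccc1
Why: Williamson O-alkylation with the same selectivity as Step 3.

Step 10
Reactants: 17; 9 iodomethane
Product: 18 1-(4,6-bis(benzyloxy)-2-methoxy-3-methylphenyl)butan-1-one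
Conditions: MeI (5 equiv), K2CO3 (4 equiv), DMF, 60 °C, 8 h
Reagents that add atoms: iodomethane, CI
Why: Williamson methylation of the chelated, hindered phenol.

Step 11
Reactants: 18
Product: 19 1-(4,6-dihydroxy-2-methoxy-3-methylphenyl)butan-1-one
Conditions: H2 (1 atm), 10% Pd/C, EtOAc/EtOH 1:1, rt, 3 h
Reagents that add atoms: none
Why: Hydrogenolytic debenzylation; the ketone and the OMe survive.

Step 12
Reactants: 19; 12 paraformaldehyde; 13 phenylboronic acid
Product: 20 2-phenyl-4H-1,3,2-benzodioxaborin of 1-(4,6-dihydroxy-5-(hydroxymethyl)-2-methoxy-3-methylphenyl)butan-1-one (masked o-QM, butyryl series)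
Conditions: (CH2O)n (4 equiv), PhB(OH)2 (1.5 equiv), EtCO2H (10 mol%), toluene, reflux, Dean–Stark, 6 h
Reagents that add atoms: paraformaldehyde, C=O; phenylboronic acid, OB(O)c1ccccc1
Why: Casiraghi boronate-directed ortho-hydroxymethylation, as in Step 6.

Step 13 (second use of the key step)
Reactants: 15; 20 (1.3 equiv)
Product: 21 Agrimol F
Conditions: 2,6-lutidine (20 mol%), MeCN/H2O 20:1, 80 °C, 16 h; silica chromatography
Reagents that add atoms: none
Why: Proposed new method: same boron-bound o-QM C-benzylation as Step 7. The only remaining C–H of 15, C5 of the central ring between two OH groups, is the sole nucleophilic site. The product has no further free ring C–H, so over-alkylation is impossible. No stereocentre is involved.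

**Compound list**
1 | phloroglucinol | Oc1cc(O)cc(O)c1 | starting material
2 | butyric acid | CCCC(=O)O | starting material
3 | 2',4',6'-trihydroxybutyrophenone | CCCC(=O)c1c(O)cc(O)cc1O | intermediate
4 | 2-methylphloroglucinol | Cc1c(O)cc(O)cc1O | starting material
5 | acetic acid | CC(=O)O | starting material
6 | 1-(2,4,6-trihydroxy-3-methylphenyl)ethanone | CC(=O)c1c(O)c(C)c(O)cc1O | intermediate
7 | benzyl bromide | BrCc1ccccc1 | starting material
8 | 1-(4,6-bis(benzyloxy)-2-hydroxy-3-methylphenyl)ethanone | CC(=O)c1c(O)c(C)c(OCc2ccccc2)cc1OCc1ccccc1 | intermediate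
9 | iodomethane | CI | starting material
10 | 1-(4,6-bis(benzyloxy)-2-methoxy-3-methylphenyl)ethanone | CC(=O)c1c(OC)c(C)c(OCc2ccccc2)cc1OCc1ccccc1 | intermediate
11 | 1-(4,6-dihydroxy-2-methoxy-3-methylphenyl)ethanone | CC(=O)c1c(OC)c(C)c(O)cc1O | intermediate
12 | paraformaldehyde (monomer shown) | C=O | starting material
13 | phenylboronic acid | OB(O)c1ccccc1 | starting material
14 | acetyl-series benzodioxaborin (masked o-QM) | CC(=O)c1c(OC)c(C)c2OB(c3ccccc3)OCc2c1O | intermediate
15 | mono-benzylated central ring (acetyl-terminal–CH2–butyrophenone) | CCCC(=O)c1c(O)c(Cc2c(O)c(C)c(OC)c(C(C)=O)c2O)c(O)cc1O | intermediate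
16 | 1-(2,4,6-trihydroxy-3-methylphenyl)butan-1-one | CCCC(=O)c1c(O)c(C)c(O)cc1O | intermediate
17 | 1-(4,6-bis(benzyloxy)-2-hydroxy-3-methylphenyl)butan-1-one | CCCC(=O)c1c(O)c(C)c(OCc2ccccc2)cc1OCc1ccccc1 | intermediate
18 | 1-(4,6-bis(benzyloxy)-2-methoxy-3-methylphenyl)butan-1-one | CCCC(=O)c1c(OC)c(C)c(OCc2ccccc2)cc1OCc1ccccc1 | intermediate
19 | 1-(4,6-dihydroxy-2-methoxy-3-methylphenyl)butan-1-one | CCCC(=O)c1c(OC)c(C)c(O)cc1O | intermediate
20 | butyryl-series benzodioxaborin (masked o-QM) | CCCC(=O)c1c(OC)c(C)c2OB(c3ccccc3)OCc2c1O | intermediate
21 | Agrimol F (achiral, no stereocentres) | CCCC(=O)c1c(O)c(Cc2c(O)c(C)c(OC)c(C(C)=O)c2O)c(O)c(Cc2c(O)c(C)c(OC)c(C(=O)CCC)c2O)c1O | target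

**Step count:** 13 steps in total. The longest linear sequence is 7 steps (4 → 6 → 8 → 10 → 11 → 14 → 15 → 21).

**Three steps most likely to fail**
1. **Step 7 (and the same chemistry in Step 13; proposed new method).** The masked o-QM may hydrolyse, or the benzylation may stall or give O-benzylation.
   - Fallback (known chemistry): convert 11 to its Mannich base (CH2O, Me2NH·HCl, EtOH) and heat it with 3 (3 equiv) in DMF at 110 °C. Thermolysis releases the free o-QM (the classic o-hydroxybenzylamine route). Use the same route in the butyryl series.
2. **Step 3 (and Step 9): regioselective 4,6-di-O-benzylation.** Some 2,4-di-O-benzyl isomer may form.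
   - Fallback: build the unit through a regiodefined route. Start from 4-O-benzyl-2,6-dihydroxyacylphenone and mono-O-methylate it. Then brominate C3 (NBS), formylate C5 (Vilsmeier), reduce the CHO to CH3 (Et3SiH/TFA), and remove the Br and Bn groups in one hydrogenolysis.
3. **Step 13: second coupling onto the hindered mono-benzylated central ring 15.**
   - Fallback: reverse the polarity. Casiraghi-hydroxymethylate 15 to give a masked o-QM on the central ring. Couple it with the nucleophilic terminal phenol 19, whose C5 is free, under aqueous-base o-QM conditions.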